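The ten-membered carbocycle (C1–C10, germacrane numbering) is closed last, at the C7–C8 bond, by an intramolecular Nozaki–Hiyama allylation. The feature exploited is the α-methylene-γ-butyrolactone (C6, C7, C11, C12, O) lying next to the oxygenated C8: read backwards, it is a 3-(bromomethyl)butenolide whose γ-carbon C7 attacks a tethered C8 aldehyde. In one operation CrCl2 forms C7–C8, closes the carbocycle onto the finished lactone and 1,10-epoxide, sets C7 (anti to the C6 substituent) and C8 (chair transition state), and unveils the exocyclic methylene. The precursor is a linear butenolide aldehyde carrying the Z-C4=C5 alkene and the C3 ester; the C8 ester is then attached with inversion.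

Key step: step 18

Remarks: Germacrane numbering is used for the target and for the matching atoms of every intermediate (C1–C10 ring carbons, C11–C13 lactone carbons with C13 the exocyclic methylene, C14 and C15 the methyls on C10 and C4). Acrolein, prop-1-yn-1-ylmagnesium bromide, but-3-yn-1-ol, oxirane, (R)-2-methylbutanoic acid, 2-(bromomethyl)acrylic acid and tiglyl alcohol are taken as commercial.
Assumption: the macrocyclic allylation is taken to follow the closed chair transition state usual for allylchromium reagents, which gives the 8S carbinol, so the C8 ester is introduced with inversion.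

Step 1
Reactants: 1 acrolein; 2 prop-1-yn-1-ylmagnesium bromide
Product: 3 rac-hex-1-en-4-yn-3-ol
Conditions: THF, −78 to 0 °C; then aq NH4Cl
Reagents that add atoms: none
Why: Grignard 1,2-addition of the alkynyl nucleophile to the enal carbonyl should give the racemic vinyl propynyl carbinol, which already holds C7, C6, C5, C4 and C15.

Step 2
Reactants: 3 rac-hex-1-en-4-yn-3-ol
Product: 5 rac-(4Z)-5-iodohexa-1,4-dien-3-ol, via cyclic alkenylaluminate 4 (not isolated)
Conditions: NaAlH2(OCH2CH2OMe)2, THF, 0 °C to rt; then I2, −78 °C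
Reagents that add atoms: iodine, II
Why: Alkoxide-directed trans-hydroalumination of the propargylic alcohol and iodinolysis of the C–Al bond with retention should place iodine on C4 cis to C6, the geometry that later becomes the Z C4=C5 alkene.

Step 3
Reactants: 5 rac-(4Z)-5-iodohexa-1,4-dien-3-ol
Product: 6 (3S,4Z)-5-iodohexa-1,4-dien-3-ol
Conditions: Ti(OiPr)4, L-(+)-diisopropyl tartrate, t-BuOOH (0.6 equiv), 4 Å molecular sieves, CH2Cl2, −20 °C
Reagents that add atoms: none
Why: Sharpless kinetic resolution: the titanium tartrate catalyst should epoxidize the vinyl group of the 3R enantiomer much faster, so that the 3S alcohol, which carries the C6 configuration of the target, is recovered.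

Step 4
Reactants: 6 (3S,4Z)-5-iodohexa-1,4-dien-3-ol
Product: 7 tert-butyl{[(3S,4Z)-5-iodohexa-1,4-dien-3-yl]oxy}dimethylsilane
Conditions: TBSCl, imidazole, DMF, rt
Reagents that add atoms: tert-butyldimethylsilyl chloride, CC(C)(C)[Si](C)(C)Cl
Why: Silylation protects the C6 hydroxyl for the coupling, oxidation and reduction steps without touching the alkenyl iodide.

Step 5
Reactants: 8 but-3-yn-1-ol
Product: 9 1-[(but-3-yn-1-yloxy)methyl]-4-methoxybenzene
Conditions: NaH, PMBCl, Bu4NI (cat.), THF, 0 °C to rt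
Reagents that add atoms: 4-methoxybenzyl chloride, COc1ccc(CCl)cc1
Why: Williamson etherification gives a protecting group on the C8 oxygen that is later removed oxidatively under neutral conditions.

Step 6
Reactants: 9 1-[(but-3-yn-1-yloxy)methyl]-4-methoxybenzene; 10 oxirane
Product: 13 (3E)-6-[(4-methoxybenzyl)oxy]-4-methylhex-3-en-1-ol, via alkenylalane 11 (not isolated), via lithium alkenylalanate 12 (not isolated)
Conditions: AlMe3, Cp2ZrCl2 (cat.), CH2Cl2, 0 °C to rt; n-BuLi, hexane–THF, −78 °C; then oxirane, −78 °C to rt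
Reagents that add atoms: trimethylaluminium, C[Al](C)C
Why: Negishi zirconium-catalysed carboalumination adds methyl and aluminium syn across the alkyne, which sets the E C1=C10 alkene with the C14 methyl, and the alanate then opens oxirane to append C2 and C3 with retention of the alkene geometry.

Step 7
Reactants: 13 (3E)-6-[(4-methoxybenzyl)oxy]-4-methylhex-3-en-1-ol
Product: 14 (3E)-6-[(4-methoxybenzyl)oxy]-4-methylhex-3-enal
Conditions: Dess–Martin periodinane, NaHCO3, CH2Cl2, 0 °C; used crude
Reagents that add atoms: none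
Why: Dess–Martin oxidation under buffered conditions should give the β,γ-unsaturated aldehyde without migration of the alkene into conjugation.

Step 8
Reactants: 7 silyl ether of the iodo dienol; 14 (3E)-6-[(4-methoxybenzyl)oxy]-4-methylhex-3-enal
Product: 16 (3E,6RS,7Z,9S)-9-[(tert-butyldimethylsilyl)oxy]-1-[(4-methoxybenzyl)oxy]-3,7-dimethylundeca-3,7,10-trien-6-ol, via alkenylchromium species 15 (not isolated)
Conditions: CrCl2, NiCl2 (1 mol %), DMSO, rt
Reagents that add atoms: none
Why: Nozaki–Hiyama–Kishi coupling: nickel-catalysed activation of the alkenyl iodide and transmetalation to chromium should give, with retention of the Z geometry, a non-basic alkenylchromium reagent that adds to the enolizable aldehyde to form C3–C4, the C3 carbinol being expected as a mixture of epimers that steps 9 and 10 funnel into one.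

Step 9
Reactants: 16 epimeric allylic alcohols
Product: 17 (3E,7Z,9S)-9-[(tert-butyldimethylsilyl)oxy]-1-[(4-methoxybenzyl)oxy]-3,7-dimethylundeca-3,7,10-trien-6-one
Conditions: Dess–Martin periodinane, NaHCO3, CH2Cl2, 0 °C
Reagents that add atoms: none
Why: Dess–Martin oxidation converts both C3 epimers into one Z-enone under non-basic conditions.

Step 10
Reactants: 17 Z-enone
Product: 18 (3E,6S,7Z,9S)-9-[(tert-butyldimethylsilyl)oxy]-1-[(4-methoxybenzyl)oxy]-3,7-dimethylundeca-3,7,10-trien-6-ol
Conditions: (R)-2-methyl-CBS-oxazaborolidine, catecholborane, toluene, −78 °C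
Reagents that add atoms: none
Why: Corey–Bakshi–Shibata reduction: the (R)-oxazaborolidine should deliver hydride to the ketone face defined by the large α-methylalkenyl and the small CH2 substituent, which gives the 3S (germacrane C3) allylic alcohol under reagent control, and catecholborane at low temperature avoids hydroboration of the alkenes.

Step 11
Reactants: 18 (6S)-allylic alcohol; 19 (R)-2-methylbutanoic acid
Product: 20 (3E,6S,7Z,9S)-9-[(tert-butyldimethylsilyl)oxy]-1-[(4-methoxybenzyl)oxy]-3,7-dimethylundeca-3,7,10-trien-6-yl (2R)-2-methylbutanoate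
Conditions: DCC, DMAP (cat.), CH2Cl2, 0 °C to rt
Reagents that add atoms: none
Why: Steglich esterification acylates the C3 alcohol with retention at C3 and at the α-carbon of the acid.

Step 12
Reactants: 20 triene ester
Product: 21 (2S,3Z,5S)-5-[(tert-butyldimethylsilyl)oxy]-1-[(2R,3R)-3-{2-[(4-methoxybenzyl)oxy]ethyl}-3-methyloxiran-2-yl]-3-methylhepta-3,6-dien-2-yl (2R)-2-methylbutanoate
Conditions: D-fructose-derived Shi ketone (0.3 equiv), KHSO5 (as Oxone), K2CO3, Bu4NHSO4, MeCN–dimethoxymethane–aq. buffer (pH 10.5), 0 °C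
Reagents that add atoms: potassium peroxymonosulfate, [K+].[O-]S(=O)(=O)OO
Why: Shi asymmetric epoxidation: the chiral dioxirane should attack the electron-rich E-trisubstituted C1=C10 alkene through the spiro transition state to give the 1R,10R epoxide, while the C4=C5 alkene (deactivated and shielded by two allylic oxygen substituents) and the terminal vinyl group react much more slowly.

Step 13
Reactants: 21 epoxy silyl ether
Product: 22 (2S,3Z,5S)-5-hydroxy-1-[(2R,3R)-3-{2-[(4-methoxybenzyl)oxy]ethyl}-3-methyloxiran-2-yl]-3-methylhepta-3,6-dien-2-yl (2R)-2-methylbutanoate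
Conditions: Bu4NF, AcOH, THF, 0 °C to rt
Reagents that add atoms: none
Why: Fluoride-mediated desilylation, buffered with acetic acid to suppress acyl migration from C3, frees the C6 hydroxyl.

Step 14
Reactants: 22 C6 alcohol; 23 2-(bromomethyl)acrylic acid
Product: 24 (2S,3Z,5S)-5-{[2-(bromomethyl)prop-2-enoyl]oxy}-1-[(2R,3R)-3-{2-[(4-methoxybenzyl)oxy]ethyl}-3-methyloxiran-2-yl]-3-methylhepta-3,6-dien-2-yl (2R)-2-methylbutanoate
Conditions: DCC, DMAP (5 mol %), CH2Cl2, −20 to 0 °C
Reagents that add atoms: none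
Why: Steglich esterification at low temperature installs C11, C12 and C13 on the C6 oxygen, the small amount of DMAP limiting allylic substitution of the bromide.

Step 15
Reactants: 24 acrylate diene
Product: 25 (2S,3Z)-4-[(2R)-4-(bromomethyl)-5-oxo-2,5-dihydrofuran-2-yl]-1-[(2R,3R)-3-{2-[(4-methoxybenzyl)oxy]ethyl}-3-methyloxiran-2-yl]-3-methylbut-3-en-2-yl (2R)-2-methylbutanoate
Conditions: second-generation Grubbs catalyst RuCl2(=CHPh)(H2IMes)(PCy3) (10 mol %), toluene, 80 °C, 5 mM
Reagents that add atoms: none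
Why: Ring-closing metathesis: the catalyst should load on the terminal vinyl group and close onto the acrylate with loss of ethylene, forming the butenolide (C7=C11) that is the lactone ring of the target in its endocyclic-alkene form.

Step 16
Reactants: 25 bromomethyl butenolide
Product: 26 (2S,3Z)-4-[(2R)-4-(bromomethyl)-5-oxo-2,5-dihydrofuran-2-yl]-1-[(2R,3R)-3-(2-hydroxyethyl)-3-methyloxiran-2-yl]-3-methylbut-3-en-2-yl (2R)-2-methylbutanoate
Conditions: DDQ, CH2Cl2–pH 7 buffer, 0 °C
Reagents that add atoms: none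
Why: Oxidative cleavage of the 4-methoxybenzyl ether by DDQ proceeds under neutral conditions that should leave the allylic bromide, butenolide, epoxide and ester intact.

Step 17
Reactants: 26 primary alcohol
Product: 27 (2S,3Z)-4-[(2R)-4-(bromomethyl)-5-oxo-2,5-dihydrofuran-2-yl]-3-methyl-1-[(2R,3R)-3-methyl-3-(2-oxoethyl)oxiran-2-yl]but-3-en-2-yl (2R)-2-methylbutanoate
Conditions: Dess–Martin periodinane, NaHCO3, CH2Cl2, 0 °C; used at once
Reagents that add atoms: none
Why: Buffered Dess–Martin oxidation gives the β,γ-epoxy aldehyde without base, so that β-elimination of the epoxide is avoided.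

Step 18
Reactants: 27 bromomethyl butenolide aldehyde
Product: 29 (1R,3S,4Z,6R,7R,8S,10R)-1,10-epoxy-8-hydroxy-3-{[(2R)-2-methylbutanoyl]oxy}germacra-4,11(13)-dien-12,6-olide, via allylchromium species 28 (not isolated)
Conditions: CrCl2 (8 equiv), THF, rt, 27 added by syringe pump over 10 h to a final 2 mM
Reagents that add atoms: none
Why: Two equivalents of CrCl2 reduce the allylic bromide to an allylchromium species (trivalent chromium) that adds to the C8 aldehyde through its γ-carbon C7 in a closed six-membered chair transition state, with allylic transposition that creates the C11=C13 exocyclic methylene; the closest known reaction type is the Nozaki–Hiyama (chromium Barbier) allylation, which in its intramolecular form is an established way to close ten-membered carbocycles. The carbocycle is closed in a 10-exo-trig mode on the aldehyde carbonyl, with the nucleophilic C7=C11 bond lying outside the new ring. C7 is controlled by the C6 stereocenter of the planar butenolide: C8 should bond to the face opposite the C5 alkenyl chain, which gives the trans-fused 6R,7R lactone. C8 is controlled by the chair: the ring locks the allyl unit in the E-type geometry (C6 trans to C13) and a pseudo-equatorial C9 chain leads to the anti adduct, the 8S alcohol. The step needs γ- over α-attack (α-attack at C13 would give a twelve-membered ring), cyclization over oligomerization and survival of the β,γ-epoxy aldehyde; these are secured by the intrinsic γ-selectivity of allylchromium reagents, slow addition at high dilution and the non-basic, aldehyde-selective character of the reagent.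

Step 19
Reactants: 30 (2E)-2-methylbut-2-en-1-ol (tiglyl alcohol)
Product: 31 [(2R,3R)-2,3-dimethyloxiran-2-yl]methanol
Conditions: Ti(OiPr)4 (10 mol %), D-(−)-diethyl tartrate, t-BuOOH, 4 Å molecular sieves, CH2Cl2, −20 °C
Reagents that add atoms: tert-butyl hydroperoxide, CC(C)(C)OO
Why: Sharpless asymmetric epoxidation: the D-(−)-tartrate catalyst should deliver oxygen to the alkene face that gives the 2R,3R epoxy alcohol, the E geometry of the alkene fixing the cis relation of the two methyl groups.

Step 20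
Reactants: 31 [(2R,3R)-2,3-dimethyloxiran-2-yl]methanol
Product: 32 (2S,3R)-2,3-dimethyloxirane-2-carboxylic acid
Conditions: RuCl3 (cat.), NaIO4, CCl4–MeCN–H2O, 0 °C to rt
Reagents that add atoms: water, O
Why: Ruthenium tetroxide oxidation (RuCl3/NaIO4) takes the primary alcohol through the aldehyde hydrate to the carboxylic acid without touching the epoxide stereocenters, the C2 descriptor changing from R to S only through the priority rules.

Step 21
Reactants: 29 macrocyclic 8S alcohol; 32 (2S,3R)-2,3-dimethyloxirane-2-carboxylic acid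
Product: 33 CNP0265335.4
Conditions: PPh3, DIAD (betaine preformed), toluene, 0 °C to rt
Reagents that add atoms: none
Why: Mitsunobu esterification: the C8 alcohol is activated as its alkoxyphosphonium ion and displaced by the carboxylate in an SN2 reaction, which should invert the 8S carbinol to the 8R ester of the target.

Compound list
1 | acrolein (prop-2-enal) | C=CC=O | starting material
2 | prop-1-yn-1-ylmagnesium bromide | CC#C[Mg]Br | starting material
3 | rac-hex-1-en-4-yn-3-ol | C=CC(O)C#CC | intermediate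
4 | sodium 2,2-bis(2-methoxyethoxy)-3-methyl-5-vinyl-2,5-dihydro-1,2-oxaaluminol-2-uide (cyclic alkenylaluminate, racemic) | [Na+].C=CC1O[Al-](OCCOC)(OCCOC)C(C)=C1 | intermediate
5 | rac-(4Z)-5-iodohexa-1,4-dien-3-ol | C=CC(O)/C=C(/C)I | intermediate
6 | (3S,4Z)-5-iodohexa-1,4-dien-3-ol | C=C[C@H](O)/C=C(/C)I | intermediate
7 | tert-butyl{[(3S,4Z)-5-iodohexa-1,4-dien-3-yl]oxy}dimethylsilane | C=C[C@H](O[Si](C)(C)C(C)(C)C)/C=C(/C)I | intermediate
8 | but-3-yn-1-ol | C#CCCO | starting material
9 | 1-[(but-3-yn-1-yloxy)methyl]-4-methoxybenzene | C#CCCOCc1ccc(OC)cc1 | intermediate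
10 | oxirane | C1CO1 | starting material
11 | {(1E)-4-[(4-methoxybenzyl)oxy]-2-methylbut-1-en-1-yl}dimethylalumane | C[Al](C)/C=C(\C)CCOCc1ccc(OC)cc1 | intermediate
12 | lithium butyl{(1E)-4-[(4-methoxybenzyl)oxy]-2-methylbut-1-en-1-yl}dimethylaluminate | [Li+].CCCC[Al-](C)(C)/C=C(\C)CCOCc1ccc(OC)cc1 | intermediate
13 | (3E)-6-[(4-methoxybenzyl)oxy]-4-methylhex-3-en-1-ol | OCC/C=C(\C)CCOCc1ccc(OC)cc1 | intermediate
14 | (3E)-6-[(4-methoxybenzyl)oxy]-4-methylhex-3-enal | O=CC/C=C(\C)CCOCc1ccc(OC)cc1 | intermediate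
15 | dichloro{(2Z,4S)-4-[(tert-butyldimethylsilyl)oxy]hexa-2,5-dien-2-yl}chromium | C=C[C@H](O[Si](C)(C)C(C)(C)C)/C=C(/C)[Cr](Cl)Cl | intermediate
16 | (3E,6RS,7Z,9S)-9-[(tert-butyldimethylsilyl)oxy]-1-[(4-methoxybenzyl)oxy]-3,7-dimethylundeca-3,7,10-trien-6-ol (both epimers at C6, the future C3) | C=C[C@H](O[Si](C)(C)C(C)(C)C)/C=C(/C)C(O)C/C=C(\C)CCOCc1ccc(OC)cc1 | intermediate
17 | (3E,7Z,9S)-9-[(tert-butyldimethylsilyl)oxy]-1-[(4-methoxybenzyl)oxy]-3,7-dimethylundeca-3,7,10-trien-6-one | C=C[C@H](O[Si](C)(C)C(C)(C)C)/C=C(/C)C(=O)C/C=C(\C)CCOCc1ccc(OC)cc1 | intermediate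
18 | (3E,6S,7Z,9S)-9-[(tert-butyldimethylsilyl)oxy]-1-[(4-methoxybenzyl)oxy]-3,7-dimethylundeca-3,7,10-trien-6-ol | C=C[C@H](O[Si](C)(C)C(C)(C)C)/C=C(/C)[C@@H](O)C/C=C(\C)CCOCc1ccc(OC)cc1 | intermediate
19 | (2R)-2-methylbutanoic acid | CC[C@@H](C)C(=O)O | starting material
20 | (3E,6S,7Z,9S)-9-[(tert-butyldimethylsilyl)oxy]-1-[(4-methoxybenzyl)oxy]-3,7-dimethylundeca-3,7,10-trien-6-yl (2R)-2-methylbutanoate | C=C[C@H](O[Si](C)(C)C(C)(C)C)/C=C(/C)[C@@H](OC(=O)[C@H](C)CC)C/C=C(\C)CCOCc1ccc(OC)cc1 | intermediate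
21 | (2S,3Z,5S)-5-[(tert-butyldimethylsilyl)oxy]-1-[(2R,3R)-3-{2-[(4-methoxybenzyl)oxy]ethyl}-3-methyloxiran-2-yl]-3-methylhepta-3,6-dien-2-yl (2R)-2-methylbutanoate | C=C[C@H](O[Si](C)(C)C(C)(C)C)/C=C(/C)[C@@H](OC(=O)[C@H](C)CC)C[C@H]1O[C@]1(C)CCOCc1ccc(OC)cc1 | intermediate
22 | (2S,3Z,5S)-5-hydroxy-1-[(2R,3R)-3-{2-[(4-methoxybenzyl)oxy]ethyl}-3-methyloxiran-2-yl]-3-methylhepta-3,6-dien-2-yl (2R)-2-methylbutanoate | C=C[C@H](O)/C=C(/C)[C@@H](OC(=O)[C@H](C)CC)C[C@H]1O[C@]1(C)CCOCc1ccc(OC)cc1 | intermediate
23 | 2-(bromomethyl)prop-2-enoic acid | C=C(CBr)C(=O)O | starting material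
24 | (2S,3Z,5S)-5-{[2-(bromomethyl)prop-2-enoyl]oxy}-1-[(2R,3R)-3-{2-[(4-methoxybenzyl)oxy]ethyl}-3-methyloxiran-2-yl]-3-methylhepta-3,6-dien-2-yl (2R)-2-methylbutanoate | C=C[C@H](OC(=O)C(=C)CBr)/C=C(/C)[C@@H](OC(=O)[C@H](C)CC)C[C@H]1O[C@]1(C)CCOCc1ccc(OC)cc1 | intermediate
25 | (2S,3Z)-4-[(2R)-4-(bromomethyl)-5-oxo-2,5-dihydrofuran-2-yl]-1-[(2R,3R)-3-{2-[(4-methoxybenzyl)oxy]ethyl}-3-methyloxiran-2-yl]-3-methylbut-3-en-2-yl (2R)-2-methylbutanoate | O=C1O[C@H](/C=C(/C)[C@@H](OC(=O)[C@H](C)CC)C[C@H]2O[C@]2(C)CCOCc2ccc(OC)cc2)C=C1CBr | intermediate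
26 | (2S,3Z)-4-[(2R)-4-(bromomethyl)-5-oxo-2,5-dihydrofuran-2-yl]-1-[(2R,3R)-3-(2-hydroxyethyl)-3-methyloxiran-2-yl]-3-methylbut-3-en-2-yl (2R)-2-methylbutanoate | O=C1O[C@H](/C=C(/C)[C@@H](OC(=O)[C@H](C)CC)C[C@H]2O[C@]2(C)CCO)C=C1CBr | intermediate
27 | (2S,3Z)-4-[(2R)-4-(bromomethyl)-5-oxo-2,5-dihydrofuran-2-yl]-3-methyl-1-[(2R,3R)-3-methyl-3-(2-oxoethyl)oxiran-2-yl]but-3-en-2-yl (2R)-2-methylbutanoate | O=C1O[C@H](/C=C(/C)[C@@H](OC(=O)[C@H](C)CC)C[C@H]2O[C@]2(C)CC=O)C=C1CBr | intermediate
28 | allylchromium dichloride derived from 27 (CH2Br replaced by CH2CrCl2, all stereocenters unchanged) | O=C1O[C@H](/C=C(/C)[C@@H](OC(=O)[C@H](C)CC)C[C@H]2O[C@]2(C)CC=O)C=C1C[Cr](Cl)Cl | intermediate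
29 | (1R,3S,4Z,6R,7R,8S,10R)-1,10-epoxy-8-hydroxy-3-{[(2R)-2-methylbutanoyl]oxy}germacra-4,11(13)-dien-12,6-olide | C=C1C(=O)O[C@@H]2/C=C(/C)[C@@H](OC(=O)[C@H](C)CC)C[C@H]3O[C@]3(C)C[C@H](O)[C@@H]12 | intermediate
30 | (2E)-2-methylbut-2-en-1-ol (tiglyl alcohol) | C/C=C(\C)CO | starting material
31 | [(2R,3R)-2,3-dimethyloxiran-2-yl]methanol | OC[C@@]1(C)O[C@@H]1C | intermediate
32 | (2S,3R)-2,3-dimethyloxirane-2-carboxylic acid | OC(=O)[C@@]1(C)O[C@@H]1C | intermediate
33 | CNP0265335.4, (1R,3S,4Z,6R,7R,8R,10R)-8-{[(2S,3R)-2,3-dimethyloxirane-2-carbonyl]oxy}-1,10-epoxy-3-{[(2R)-2-methylbutanoyl]oxy}germacra-4,11(13)-dien-12,6-olide | C=C1C(=O)O[C@@H]2/C=C(/C)[C@@H](OC(=O)[C@H](C)CC)C[C@H]3O[C@]3(C)C[C@@H](OC(=O)[C@@]3(C)O[C@@H]3C)[C@@H]12 | target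

Total step count: 21 steps.
Longest linear sequence: 16 steps (steps 1–4, 8–18 and 21, from acrolein). Steps 5–7 and steps 19–20 are side branches that join at steps 8 and 21.

Steps most likely to fail

Step 18. The β,γ-epoxy aldehyde may be lost before ring closure through opening or β-elimination of the epoxide at the Lewis-acidic trivalent chromium. The allylchromium species may also react intermolecularly, and the tether may erode the chair preference at C8. The fallback sets out from 26 and comes back at 29. Palladium-catalysed borylation of the allylic bromide (B2pin2, Pd2(dba)3, toluene, 50 °C) should give the pinacol allylboronate alcohol F1. Buffered Dess–Martin oxidation should then give the pinacol allylboronate aldehyde F2. Heating F2 in dilute toluene (80 °C) closes the ring by a metal-free intramolecular allylboration through the same chair arrangement, and mild hydrolysis of the borate gives 29.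

Step 21. Elimination from the alkoxyphosphonium ion toward the acidic C7 hydrogen may compete with inversion, as may slow displacement at the hindered ring carbinol with partial retention. The fallback sets out from 29 and comes back at 33. Dess–Martin oxidation should give the 8-ketone F3. Luche reduction (NaBH4, CeCl3, MeOH, −78 °C), with hydride expected on the more exposed face, should give the 8R alcohol F4. Yamaguchi esterification with 32 (2,4,6-trichlorobenzoyl chloride, Et3N, DMAP, toluene) then acylates F4 with retention to give 33. F4 is also the compound that would be acylated directly if the cyclization itself favoured the 8R carbinol.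

Step 10. The skipped Z-dienone may drift before it is reduced (alkene migration into conjugation, Z-to-E isomerization), and the twisted Z-enone may give weaker facial discrimination. The fallback sets out from 7 and 14 and comes back at 18. The oxidation–reduction relay of steps 8–10 is replaced by a reagent-controlled asymmetric Nozaki–Hiyama–Kishi coupling (CrCl2, NiCl2, chiral oxazoline sulfonamide ligand, Et3N, THF–MeCN). This should form C3–C4 and the 3S carbinol in one step, and no new compound is made.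

Further compounds
F1 | step 18 | (2S,3Z)-1-[(2R,3R)-3-(2-hydroxyethyl)-3-methyloxiran-2-yl]-3-methyl-4-{(2R)-5-oxo-4-[(4,4,5,5-tetramethyl-1,3,2-dioxaborolan-2-yl)methyl]-2,5-dihydrofuran-2-yl}but-3-en-2-yl (2R)-2-methylbutanoate | O=C1O[C@H](/C=C(/C)[C@@H](OC(=O)[C@H](C)CC)C[C@H]2O[C@]2(C)CCO)C=C1CB3OC(C)(C)C(C)(C)O3
F2 | step 18 | (2S,3Z)-3-methyl-1-[(2R,3R)-3-methyl-3-(2-oxoethyl)oxiran-2-yl]-4-{(2R)-5-oxo-4-[(4,4,5,5-tetramethyl-1,3,2-dioxaborolan-2-yl)methyl]-2,5-dihydrofuran-2-yl}but-3-en-2-yl (2R)-2-methylbutanoate | O=C1O[C@H](/C=C(/C)[C@@H](OC(=O)[C@H](C)CC)C[C@H]2O[C@]2(C)CC=O)C=C1CB3OC(C)(C)C(C)(C)O3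
F3 | step 21 | (1R,3S,4Z,6R,7S,10R)-1,10-epoxy-3-{[(2R)-2-methylbutanoyl]oxy}-8-oxogermacra-4,11(13)-dien-12,6-olide (C7 spatially unchanged, descriptor changed by the priority rules) | C=C1C(=O)O[C@@H]2/C=C(/C)[C@@H](OC(=O)[C@H](C)CC)C[C@H]3O[C@]3(C)CC(=O)[C@@H]12
F4 | step 21 | (1R,3S,4Z,6R,7R,8R,10R)-1,10-epoxy-8-hydroxy-3-{[(2R)-2-methylbutanoyl]oxy}germacra-4,11(13)-dien-12,6-olide | C=C1C(=O)O[C@@H]2/C=C(/C)[C@@H](OC(=O)[C@H](C)CC)C[C@H]3O[C@]3(C)C[C@@H](O)[C@@H]12
F0 | step 10 | none | none
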